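**Retrosynthetic overview**

- The target is a hemiketal: C4 carries OH and the 2'-oxygen of ring B, so C3–C4 is read as an O-acetyl group on the ring B phenol, and C2 (bound to O1, H and C1') as the formyl carbon of 2,6-dihydroxybenzaldehyde. C4a is the only unsubstituted carbon of ring A, ortho to O1 and activated by O1, the 5-methoxy oxygen and the pyran oxygen on C7; this makes the key step possible.
- Key disconnection (C2–C3 and C4–C4a): a chiral-anion-controlled cationic (4+2) annulation. An O-aryl oxocarbenium ion at C2 is attacked by a silyl ketene acetal tethered through the ring B oxygen, and the resulting silylated lactone cation is arylated by C4a. This builds the dibenzo-fused 2,6-dioxabicyclo[3.3.1]nonane core and both stereocentres at once.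
- The cyclisation precursor comes from 2,6-diacetoxybenzaldehyde, pivaloyl chloride and the ring A chromenol (α-chloroalkyl ester formation, O-alkylation, O-silylation of both acetate enolates).
- The chromenol comes from 5-methoxyresorcinol: directed lithiation and prenylation between the two oxygens, then chromenylation of the symmetrical 2-prenylresorcinol with 3-methylbut-2-enal (regiochemistry fixed by symmetry).
- Order of ring formation: dimethylpyran ring first, then the ring B dihydropyran ring (O–C4–C3–C2–C1'–C2') and ring C together in the key step; two deprotections finish the route.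

Key step: step 8

Assumption: the ring-closed hemiketal (4,2'-epoxyflavan-4-ol) is taken to be the stable tautomer of the corresponding 2',6'-dihydroxyflavanone. Flavan numbering is used for the core (O1, C2, C3, C4, C4a, C5–C8, C8a; ring B C1'–C6'; ring A is the chromene-fused benzene ring, ring C the O1–C2–C3–C4–C4a–C8a ring).

**Route**

Step 1
Reactants: 1 5-methoxybenzene-1,3-diol (5-methoxyresorcinol)
Product: 2 1-methoxy-3,5-bis(methoxymethoxy)benzene
Conditions: NaH (2.2 equiv), chloromethyl methyl ether (2.2 equiv), DMF, 0 °C to rt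
Reagents that add atoms: chloromethyl methyl ether, COCCl
Why: Williamson-type O-alkylation of both phenoxides with the α-chloro ether installs the two methoxymethyl ethers that later direct the lithiation.

Step 2
Reactants: 2 1-methoxy-3,5-bis(methoxymethoxy)benzene
Product: 4 5-methoxy-1,3-bis(methoxymethoxy)-2-(3-methylbut-2-en-1-yl)benzene, via aryllithium 3 (not isolated)
Conditions: n-BuLi (1.1 equiv), TMEDA, THF, 0 °C; then 1-bromo-3-methylbut-2-ene, −78 °C to rt
Reagents that add atoms: 1-bromo-3-methylbut-2-ene (prenyl bromide), CC(C)=CCBr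
Why: Directed ortho-metalation takes place at the carbon flanked by the two chelating methoxymethoxy groups, and the aryllithium is alkylated at the primary carbon of the allylic bromide.

Step 3
Reactants: 4 5-methoxy-1,3-bis(methoxymethoxy)-2-(3-methylbut-2-en-1-yl)benzene
Product: 5 5-methoxy-2-(3-methylbut-2-en-1-yl)benzene-1,3-diol
Conditions: HCl (cat.), MeOH, 40 °C
Reagents that add atoms: none
Why: Acid-catalysed acetal exchange with methanol removes both methoxymethyl groups under conditions mild enough to leave the ortho-prenyl group uncyclised.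

Step 4
Reactants: 5 5-methoxy-2-(3-methylbut-2-en-1-yl)benzene-1,3-diol
Product: 7 5-methoxy-2,2-dimethyl-8-(3-methylbut-2-en-1-yl)-2H-chromen-7-ol, via 1-oxatriene 6 (not isolated)
Conditions: 3-methylbut-2-enal (1.0 equiv), ethylenediammonium diacetate (10 mol%), toluene, reflux
Reagents that add atoms: 3-methylbut-2-enal, CC(C)=CC=O
Why: Ammonium-acetate-catalysed Knoevenagel-type condensation at C4 (equivalent to C6 by symmetry, the only free nucleophilic positions) gives the 1-oxatriene, which closes by oxa-6π electrocyclisation to the 2,2-dimethyl-2H-chromene, so that no regiochemical choice arises.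

Step 5
Reactants: 8 2,6-dihydroxybenzaldehyde
Product: 9 2-formyl-1,3-phenylene diacetate (2,6-diacetoxybenzaldehyde)
Conditions: Ac2O (2.5 equiv), Et3N, DMAP (cat.), CH2Cl2, 0 °C to rt
Reagents that add atoms: acetic anhydride, CC(=O)OC(C)=O
Why: Nucleophilic catalysis by DMAP acetylates both hydrogen-bonded phenols and thereby places the two-carbon unit (C3–C4) on the ring B oxygen.

Step 6
Reactants: 9 2-formyl-1,3-phenylene diacetate; 7 5-methoxy-2,2-dimethyl-8-(3-methylbut-2-en-1-yl)-2H-chromen-7-ol
Product: 11 racemic (2,6-diacetoxyphenyl){[5-methoxy-2,2-dimethyl-8-(3-methylbut-2-en-1-yl)-2H-chromen-7-yl]oxy}methyl 2,2-dimethylpropanoate, via α-chloro ester 10 (not isolated)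
Conditions: pivaloyl chloride, ZnCl2 (2 mol%), CH2Cl2, 0 °C to rt; then 7, i-Pr2NEt, n-Bu4NI (10 mol%), CH2Cl2, 0 °C to rt
Reagents that add atoms: pivaloyl chloride, CC(C)(C)C(Cl)=O
Why: ZnCl2-catalysed addition of the acyl chloride across the aldehyde gives the α-chloroalkyl ester, which alkylates the phenol oxygen of 7 under amine/iodide conditions in the way chloromethyl pivalate and α-chloro ethers do, the weak base keeping acyl transfer from the aryl acetates slow; the acetal centre is formed racemic and is planarised in step 8.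

Step 7
Reactants: 11 racemic (2,6-diacetoxyphenyl){[5-methoxy-2,2-dimethyl-8-(3-methylbut-2-en-1-yl)-2H-chromen-7-yl]oxy}methyl 2,2-dimethylpropanoate
Product: 13 racemic (2,6-bis{[1-(tert-butyldimethylsilyloxy)ethenyl]oxy}phenyl){[5-methoxy-2,2-dimethyl-8-(3-methylbut-2-en-1-yl)-2H-chromen-7-yl]oxy}methyl 2,2-dimethylpropanoate, via dilithium bis-enolate 12 (not isolated)
Conditions: LiN(i-Pr)2 (2.3 equiv), THF, −78 °C, 15 min; then t-BuMe2SiCl (2.6 equiv), DMPU, −78 to −40 °C; non-aqueous work-up, used crude
Reagents that add atoms: tert-butyldimethylsilyl chloride, CC(C)(C)[Si](C)(C)Cl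
Why: Kinetic deprotonation of the two aryl acetates (the pivalate has no α-hydrogen) and O-silylation of the enolates in the presence of DMPU gives the bis(silyl ketene acetal), as for phenyl acetate.

Step 8
Reactants: 13 racemic (2,6-bis{[1-(tert-butyldimethylsilyloxy)ethenyl]oxy}phenyl){[5-methoxy-2,2-dimethyl-8-(3-methylbut-2-en-1-yl)-2H-chromen-7-yl]oxy}methyl 2,2-dimethylpropanoate
Product: 16 (2R,4S)-4-(tert-butyldimethylsilyloxy)-4,2'-epoxy-5-methoxy-6'',6''-dimethyl-8-(3-methylbut-2-en-1-yl)pyrano[2'',3'':7,6]flavan-6'-yl acetate, via oxocarbenium ion 14 (not isolated), via silylated lactone cation 15 (not isolated)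
Conditions: confined chiral imidodiphosphorimidate Brønsted acid (IDPi, 5 mol%), 4 Å MS, toluene/CH2Cl2, −78 to −40 °C; aq. NaHCO3
Reagents that add atoms: none
Why: Proposed new method: the chiral acid (silylated in situ by a trace of 13) transfers silyl to the pivalate carbonyl, the racemic acetal ionises to the planar O-aryl oxocarbenium ion 14 paired with the confined chiral anion, the tethered ketene acetal carbon adds to C2, and the silylated lactone cation 15 is arylated at once by C4a of ring A, so that C2–C3 and C4–C4a are formed in one cationic (4+2) annulation. The closest known reactions are the oxa-Povarov reaction of O-aryl oxocarbenium ions with alkenes and the chiral-anion-catalysed Mukaiyama-type addition of silyl ketene acetals to oxocarbenium ions generated from acetal esters; the tethered ketene acetal as two-carbon partner and the enantiocontrol on an acyclic O-aryl oxocarbenium ion are the untested elements. The ring B dihydropyran ring (O–C4–C3–C2–C1'–C2') closes in a 6-(enolendo)-exo-trig addition and ring C (O1–C2–C3–C4–C4a–C8a) in a 6-exo-trig Friedel–Crafts closure on the carboxonium carbon. C2 is set by the chiral anion, which is to direct the ketene acetal to the Re face of the oxocarbenium carbon (the catalyst antipode is chosen accordingly, and both enantiomers of 13 converge on 14), and C4 follows from C2 because the O1 tether can deliver C4a only to the face of C4 syn to O1. The step needs pivalate and not the aryloxide to leave, the ketene acetal and not the prenyl or chromene alkene to attack C2, and arylation at C4a only: the acyloxy group is the better leaving group and the poorer donor, the ketene acetal is by far the strongest π-nucleophile and reacts through a six-membered transition state, and C4a is the only free position of ring A, ortho to O1 and activated by three oxygens. The second ketene acetal takes up the proton set free on rearomatisation and hands its silyl group to the next pivalate, which keeps free acid from building up, turns the catalyst over and leaves the 6'-acetate.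

Step 9
Reactants: 16 (2R,4S)-4-(tert-butyldimethylsilyloxy)-4,2'-epoxy-5-methoxy-6'',6''-dimethyl-8-(3-methylbut-2-en-1-yl)pyrano[2'',3'':7,6]flavan-6'-yl acetate
Product: 17 (2R,4S)-4-(tert-butyldimethylsilyloxy)-4,2'-epoxy-5-methoxy-6'',6''-dimethyl-8-(3-methylbut-2-en-1-yl)pyrano[2'',3'':7,6]flavan-6'-ol
Conditions: K2CO3 (0.2 equiv), MeOH, 0 °C
Reagents that add atoms: none
Why: Carbonate-catalysed methanolysis (transesterification) removes the aryl acetate while the silyl ketal keeps the bicycle locked, so that C2 cannot epimerise by ring opening.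

Step 10
Reactants: 17 (2R,4S)-4-(tert-butyldimethylsilyloxy)-4,2'-epoxy-5-methoxy-6'',6''-dimethyl-8-(3-methylbut-2-en-1-yl)pyrano[2'',3'':7,6]flavan-6'-ol
Product: 18 (2R,4R)-4,2'-epoxy-5-methoxy-6'',6''-dimethyl-8-(3-methylbut-2-en-1-yl)pyrano[2'',3'':7,6]flavan-4,6'-diol (target)
Conditions: HF·pyridine, pyridine/THF, 0 °C to rt
Reagents that add atoms: none
Why: Fluoride-mediated desilylation cleaves the silicon–oxygen bond of the bridgehead silyl ketal under buffered conditions that leave the alkenes and C2 untouched, and the hemiketal should stay ring-closed (the C4 descriptor changes from S to R through the priority rules only).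

**Compound list**

1 | 5-methoxybenzene-1,3-diol | COc1cc(O)cc(O)c1 | starting material
2 | 1-methoxy-3,5-bis(methoxymethoxy)benzene | COCOc1cc(OC)cc(OCOC)c1 | intermediate
3 | [4-methoxy-2,6-bis(methoxymethoxy)phenyl]lithium | COCOc1cc(OC)cc(OCOC)c1[Li] | intermediate
4 | 5-methoxy-1,3-bis(methoxymethoxy)-2-(3-methylbut-2-en-1-yl)benzene | COCOc1cc(OC)cc(OCOC)c1CC=C(C)C | intermediate
5 | 5-methoxy-2-(3-methylbut-2-en-1-yl)benzene-1,3-diol | COc1cc(O)c(CC=C(C)C)c(O)c1 | intermediate
6 | 3-hydroxy-5-methoxy-6-(3-methylbut-2-en-1-ylidene)-2-(3-methylbut-2-en-1-yl)cyclohexa-2,4-dien-1-one (1-oxatriene) | O=C1C(CC=C(C)C)=C(O)C=C(OC)C1=CC=C(C)C | intermediate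
7 | 5-methoxy-2,2-dimethyl-8-(3-methylbut-2-en-1-yl)-2H-chromen-7-ol | COc1cc(O)c(CC=C(C)C)c2OC(C)(C)C=Cc12 | intermediate
8 | 2,6-dihydroxybenzaldehyde | O=Cc1c(O)cccc1O | starting material
9 | 2-formyl-1,3-phenylene diacetate | CC(=O)Oc1cccc(OC(C)=O)c1C=O | intermediate
10 | racemic chloro(2,6-diacetoxyphenyl)methyl 2,2-dimethylpropanoate | CC(=O)Oc1cccc(OC(C)=O)c1C(Cl)OC(=O)C(C)(C)C | intermediate
11 | racemic (2,6-diacetoxyphenyl){[5-methoxy-2,2-dimethyl-8-(3-methylbut-2-en-1-yl)-2H-chromen-7-yl]oxy}methyl 2,2-dimethylpropanoate | CC(=O)Oc1cccc(OC(C)=O)c1C(OC(=O)C(C)(C)C)Oc1cc(OC)c2C=CC(C)(C)Oc2c1CC=C(C)C | intermediate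
12 | dilithium bis-enolate of 11 | C=C(O[Li])Oc1cccc(OC(=C)O[Li])c1C(OC(=O)C(C)(C)C)Oc1cc(OC)c2C=CC(C)(C)Oc2c1CC=C(C)C | intermediate
13 | racemic (2,6-bis{[1-(tert-butyldimethylsilyloxy)ethenyl]oxy}phenyl){[5-methoxy-2,2-dimethyl-8-(3-methylbut-2-en-1-yl)-2H-chromen-7-yl]oxy}methyl 2,2-dimethylpropanoate | C=C(O[Si](C)(C)C(C)(C)C)Oc1cccc(OC(=C)O[Si](C)(C)C(C)(C)C)c1C(OC(=O)C(C)(C)C)Oc1cc(OC)c2C=CC(C)(C)Oc2c1CC=C(C)C | intermediate
14 | O-aryl oxocarbenium ion: (2,6-bis{[1-(tert-butyldimethylsilyloxy)ethenyl]oxy}benzylidene)[5-methoxy-2,2-dimethyl-8-(3-methylbut-2-en-1-yl)-2H-chromen-7-yl]oxonium | C=C(O[Si](C)(C)C(C)(C)C)Oc1cccc(OC(=C)O[Si](C)(C)C(C)(C)C)c1C=[O+]c1cc(OC)c2C=CC(C)(C)Oc2c1CC=C(C)C | intermediate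
15 | (4R)-2-(tert-butyldimethylsilyloxy)-5-{[1-(tert-butyldimethylsilyloxy)ethenyl]oxy}-4-{[5-methoxy-2,2-dimethyl-8-(3-methylbut-2-en-1-yl)-2H-chromen-7-yl]oxy}-3,4-dihydrochromenylium (chromenylium numbering; its C4 is flavan C2) | C=C(O[Si](C)(C)C(C)(C)C)Oc1cccc2[O+]=C(O[Si](C)(C)C(C)(C)C)C[C@@H](Oc3cc(OC)c4C=CC(C)(C)Oc4c3CC=C(C)C)c12 | intermediate
16 | (2R,4S)-4-(tert-butyldimethylsilyloxy)-4,2'-epoxy-5-methoxy-6'',6''-dimethyl-8-(3-methylbut-2-en-1-yl)pyrano[2'',3'':7,6]flavan-6'-yl acetate | COc1c2c(c(CC=C(C)C)c3c1[C@@]1(O[Si](C)(C)C(C)(C)C)C[C@@H](O3)c3c(OC(C)=O)cccc3O1)OC(C)(C)C=C2 | intermediate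
17 | (2R,4S)-4-(tert-butyldimethylsilyloxy)-4,2'-epoxy-5-methoxy-6'',6''-dimethyl-8-(3-methylbut-2-en-1-yl)pyrano[2'',3'':7,6]flavan-6'-ol | COc1c2c(c(CC=C(C)C)c3c1[C@@]1(O[Si](C)(C)C(C)(C)C)C[C@@H](O3)c3c(O)cccc3O1)OC(C)(C)C=C2 | intermediate
18 | (2R,4R)-4,2'-epoxy-5-methoxy-6'',6''-dimethyl-8-(3-methylbut-2-en-1-yl)pyrano[2'',3'':7,6]flavan-4,6'-diol | COc1c2c(c(CC=C(C)C)c3c1[C@@]1(O)C[C@@H](O3)c3c(O)cccc3O1)OC(C)(C)C=C2 | target

**Step count and risks**

Total step count: 10. Longest linear sequence: 9 steps (steps 1–4, then 6–10, from 5-methoxyresorcinol).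

Steps most likely to fail:

Step 8. The ion pair may discriminate the two faces of the oxocarbenium carbon poorly. The cation may also stop at the lactone stage and lose the ring A phenol by β-elimination before the arene closes. Fallback: from 13, the same connectivity is made without a chiral catalyst, with t-BuMe2SiOSO2CF3 (10 mol%) in CH2Cl2 at −78 °C to 0 °C (silyl-triflate-promoted addition of a silyl ketene acetal to an α-acyloxy ether, then Friedel–Crafts closure of the silylated lactone on warming). This should give the racemic silyl ketal acetate F1. Its enantiomers are separated by preparative chromatography on a chiral stationary phase (supercritical CO2/alcohol); the (2R,4S) enantiomer is 16, where the route is rejoined before step 9.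

Step 6. Acyl transfer from the aryl acetates to the phenol, C-alkylation of ring A at C4a, or incomplete addition of the acyl chloride to the hindered aldehyde may erode the coupling. Fallback: from 9 and 7, by acetal exchange instead of halide displacement. Aldehyde 9 with pivalic anhydride and FeCl3 (cat.) should give the acylal (2,6-diacetoxyphenyl)methylene bis(2,2-dimethylpropanoate) F2. Chromenol 7 with hexamethyldisilazane should give its trimethylsilyl ether F3. Me3SiOSO2CF3 (cat.) in CH2Cl2 at −78 °C should then exchange one pivalate of F2 for the aryloxy group of F3 (silyl-triflate-catalysed acetal exchange with a silyl ether), which returns to 11.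

Step 7. The aryl acetate enolates may fragment to ketene and phenoxide, be silylated on carbon, or attack the neighbouring acetal ester before they are trapped. Fallback: from 11, without strong base and without isolating a ketene acetal. Me3SiOSO2CF3/i-Pr2NEt in CH2Cl2 (soft enolisation to the silyl ketene acetal and Mukaiyama-type addition to the acetal ester in one pot) should give the racemic lactone 4-{[5-methoxy-2,2-dimethyl-8-(3-methylbut-2-en-1-yl)-2H-chromen-7-yl]oxy}-2-oxochroman-5-yl acetate F4. BF3·OEt2 in CH2Cl2 should then close ring C by intramolecular Friedel–Crafts addition to the lactone carbonyl and give the racemic hemiketal acetate F5. K2CO3/MeOH should give the racemic hemiketal diol F6, and preparative chromatography on a chiral stationary phase returns to 18.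

Further compounds
F1 | step 8 | racemic 4-(tert-butyldimethylsilyloxy)-4,2'-epoxy-5-methoxy-6'',6''-dimethyl-8-(3-methylbut-2-en-1-yl)pyrano[2'',3'':7,6]flavan-6'-yl acetate | COc1c2c(c(CC=C(C)C)c3c1C1(O[Si](C)(C)C(C)(C)C)CC(O3)c3c(OC(C)=O)cccc3O1)OC(C)(C)C=C2
F2 | step 6 | (2,6-diacetoxyphenyl)methylene bis(2,2-dimethylpropanoate) | CC(=O)Oc1cccc(OC(C)=O)c1C(OC(=O)C(C)(C)C)OC(=O)C(C)(C)C
F3 | step 6 | {[5-methoxy-2,2-dimethyl-8-(3-methylbut-2-en-1-yl)-2H-chromen-7-yl]oxy}trimethylsilane | COc1cc(O[Si](C)(C)C)c(CC=C(C)C)c2OC(C)(C)C=Cc12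
F4 | step 7 | racemic 4-{[5-methoxy-2,2-dimethyl-8-(3-methylbut-2-en-1-yl)-2H-chromen-7-yl]oxy}-2-oxochroman-5-yl acetate | CC(=O)Oc1cccc2OC(=O)CC(Oc3cc(OC)c4C=CC(C)(C)Oc4c3CC=C(C)C)c12
F5 | step 7 | racemic 4,2'-epoxy-4-hydroxy-5-methoxy-6'',6''-dimethyl-8-(3-methylbut-2-en-1-yl)pyrano[2'',3'':7,6]flavan-6'-yl acetate | COc1c2c(c(CC=C(C)C)c3c1C1(O)CC(O3)c3c(OC(C)=O)cccc3O1)OC(C)(C)C=C2
F6 | step 7 | racemic 4,2'-epoxy-5-methoxy-6'',6''-dimethyl-8-(3-methylbut-2-en-1-yl)pyrano[2'',3'':7,6]flavan-4,6'-diol | COc1c2c(c(CC=C(C)C)c3c1C1(O)CC(O3)c3c(O)cccc3O1)OC(C)(C)C=C2
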